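**Assumption:** the target SMILES has no stereocentres and does not specify the configuration of the biaryl (C3–C3') axis, so I treat the target as achiral or a freely interconverting atropisomer pair and make it without stereocontrol. It is 2,2'-diphenyl-3,3'-bichromone (3,3'-biflavone, C30H18O4).

## Retrosynthesis
1. The C3–C3' biaryl bond is disconnected to two equivalents of 3-iodoflavone (reductive Ullmann homocoupling, the last step).
2. 3-Iodoflavone is disconnected by cyclodehydration to the 2-iodo-1-(2-hydroxyphenyl)-3-phenylpropane-1,3-dione, so the pyranone ring forms before the biaryl bond.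
3. The iodo-diketone comes from iodination of the central carbon of 1-(2-hydroxyphenyl)-3-phenylpropane-1,3-dione.
4. That diketone is made by Baker–Venkataraman rearrangement of 2-acetylphenyl benzoate, which comes from 2'-hydroxyacetophenone and benzoyl chloride.

## Forward route

**Step 1**
Reactants: 1 (2'-hydroxyacetophenone), 2 (benzoyl chloride)
Product: 3 (2-acetylphenyl benzoate)
Conditions: pyridine, CH2Cl2, 0 °C to rt
Reagents that add atoms: benzoyl chloride, O=C(Cl)c1ccccc1 (supplies the benzoyl group)
Why: Pyridine-promoted O-acylation of the phenol (Schotten–Baumann-type esterification) gives the ester, and no stereocentre is formed.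

**Step 2**
Reactants: 3 (2-acetylphenyl benzoate)
Product: 4 (1-(2-hydroxyphenyl)-3-phenylpropane-1,3-dione)
Conditions: KOtBu, THF, rt, then aqueous HCl workup
Reagents that add atoms: none (an isomerisation)
Why: Baker–Venkataraman rearrangement, in which the ketone enolate attacks the ester intramolecularly and the ring opens to the 1,3-diketone phenoxide, which is protonated on workup. No stereocentre is formed (the product is a mixture of enol tautomers).

**Step 3**
Reactants: 4 (diketone), 5 (N-iodosuccinimide)
Product: 6 (2-iodo-1-(2-hydroxyphenyl)-3-phenylpropane-1,3-dione)
Conditions: NIS (1.0 equiv), MeCN, rt, dark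
Reagents that add atoms: N-iodosuccinimide, O=C1CCC(=O)N1I (supplies I)
Why: Electrophilic α-iodination of the enolised 1,3-diketone occurs at the doubly activated central carbon, which is far more nucleophilic than the H-bonded, acyl-deactivated phenol ring. The product is an epimerisable CH–I centre that is destroyed in the next step.

**Step 4**
Reactants: 6 (iodo-diketone)
Product: 7 (3-iodoflavone)
Conditions: cat. H2SO4, AcOH, 100 °C, 1 h
Reagents that add atoms: none (loses H2O)
Why: Acid-catalysed intramolecular attack of the phenol on the benzoyl carbonyl, then dehydration, forms the chromone ring (cyclodehydration, as in Kostanecki-type flavone formation). It places iodine at C3 and removes the CH–I stereocentre by forming the C2=C3 bond.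

**Step 5**
Reactants: 7 (3-iodoflavone, 2 equiv)
Product: 8 (3,3'-biflavone, the target)
Conditions: activated Cu powder, DMF, 130–140 °C, Ar, 12 h
Reagents that add atoms: none (Cu is consumed as CuI)
Why: Ullmann reductive homocoupling joins the two C(sp2)–I positions to make the C3–C3' bond. The ketone, enone and aryl ether oxygens tolerate these conditions, and the achiral biaryl is formed without stereocontrol, as assumed.

## Self-check
- **Target match:** 8 has two chromen-4-one rings joined at C3–C3', with a phenyl at each C2 and no other substituents, matching O=c1c(-c2c(-c3ccccc3)oc3ccccc3c2=O)c(-c2ccccc2)oc2ccccc12.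
- **Atom balance:**
  - 1 (C8H8O2) + 2 (C7H5ClO) gives 3 (C15H12O3) plus HCl.
  - 3 isomerises to 4 (C15H12O3).
  - 4 + NIS gives 6 (C15H11IO3) plus succinimide.
  - 6 gives 7 (C15H9IO2) plus H2O.
  - 2 × 7 gives 8 (C30H18O4) plus I2, taken up by Cu as CuI.
- **Functional-group survival:** Nothing present in steps 1–4 is sensitive to the conditions used. In step 5 the aryl iodide is the only reactive site, and Cu does not reduce the chromone carbonyl.
- **Stereochemistry:** The target has no specified stereocentres, and none is created or lost beyond the transient CH–I centre in 6.

## Compound list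
1 | 2'-hydroxyacetophenone | CC(=O)c1ccccc1O | starting material
2 | benzoyl chloride | O=C(Cl)c1ccccc1 | starting material
3 | 2-acetylphenyl benzoate | CC(=O)c1ccccc1OC(=O)c1ccccc1 | intermediate
4 | 1-(2-hydroxyphenyl)-3-phenylpropane-1,3-dione | O=C(CC(=O)c1ccccc1)c1ccccc1O | intermediate
5 | N-iodosuccinimide | O=C1CCC(=O)N1I | starting material (reagent)
6 | 2-iodo-1-(2-hydroxyphenyl)-3-phenylpropane-1,3-dione (racemic, achiral in practice through enolisation) | O=C(C(I)C(=O)c1ccccc1)c1ccccc1O | intermediate
7 | 3-iodoflavone (3-iodo-2-phenylchromen-4-one) | O=c1c(I)c(-c2ccccc2)oc2ccccc12 | intermediate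
8 | 3,3'-biflavone (achiral as drawn, no stereocentres) | O=c1c(-c2c(-c3ccccc3)oc3ccccc3c2=O)c(-c2ccccc2)oc2ccccc12 | target

**Total steps:** 5. **Longest linear sequence:** 5 (1 → 3 → 4 → 6 → 7 → 8).

## Three steps most likely to fail
1. **Step 5, Ullmann homocoupling.** The product is a tetra-ortho-substituted biaryl, and Cu may give only reduction to flavone.
   - Fallback: convert 7 to the 3-Bpin flavone (Miyaura borylation) and run a Pd/SPhos Suzuki coupling with a second equivalent of 7.
2. **Step 4 (with step 3), iodination and cyclisation.** The C–I bond may be lost (protodeiodination) under hot acid, or the iodo-diketone may be unstable.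
   - Fallback: cyclise 4 to flavone first, brominate C2=C3 with Br2 and eliminate with Et3N to give 3-bromoflavone, then use that in the coupling.
3. **Step 2, Baker–Venkataraman.** Competing ester hydrolysis or self-condensation can lower the yield.
   - Fallback: skip the ester and make 4 directly by Claisen condensation of 2'-hydroxyacetophenone with methyl benzoate (2 equiv NaH or LiHMDS, THF). Alternatively, buy 4 (1-(2-hydroxyphenyl)-3-phenylpropane-1,3-dione) directly.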